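## Retrosynthetic overview

1. Rings A and B, with C5, C9 and C10 already set, come intact from (+)-sclareolide 1. No carbocycle is formed; the lactone ring is opened (step 1), re-closed (step 4) and opened again (step 8).
2. Ring B oxygens are traced back through Δ7 ester 2, enone 3, 6β-allylic alcohol 4, β-epoxide 5 and dihydroxy lactone 6 (C8–O re-made with inversion by the C12 carboxyl) to lactol 7.
3. Side-chain partner: but-3-en-2-ol 8 and 1-phenyl-1H-tetrazole-5-thiol 9 give sulfide 10, then sulfone 11.
4. Key disconnection C12=C13: the α-sulfonyl carbanion of 11 makes C13 nucleophilic, although it is the electrophilic carbonyl carbon in methyl vinyl ketone. It joins the electrophilic C12 of 7, and the oxygen leaves with SO2 and tetrazolate, giving triol diene 12.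
5. Last disconnection is the C7 acetate: 12 gives target 13 by selective acylation.

Assumption: labdane numbering is used; the SMILES is read as (5S,6S,7S,8S,9R,10S,12E), i.e. 5α-H, 6β-OH, 7β-OAc, 8α-OH/8β-Me, 9α-H, 10β-Me; 1, 8 and 9 are taken as commercial.

## Route

Step 1
Reactants: 1 (+)-sclareolide (13,14,15,16-tetranorlabdano-12,8α-lactone)
Product: 2 methyl 13,14,15,16-tetranorlabd-7-en-12-oate (5α-H, 9α-H, 10β-Me)
Conditions: MeOH, conc. H2SO4, reflux, 24 h; AgNO3–SiO2 chromatography
Reagents that add atoms: methanol, CO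
Why: Acid-mediated lactone opening–dehydration with in-situ Fischer esterification (E1 at the tertiary C8–O bond) should favour the trisubstituted endocyclic Δ7 alkene over the exocyclic Δ8(17) isomer under equilibrating conditions, creating no stereocentre and leaving C5, C9 and C10 as they are.

Step 2
Reactants: 2 methyl 13,14,15,16-tetranorlabd-7-en-12-oate
Product: 3 methyl 6-oxo-13,14,15,16-tetranorlabd-7-en-12-oate
Conditions: t-BuOOH (70% aq., 5 equiv), Rh2(cap)4 (cap = caprolactamate, 1 mol %), K2CO3, CH2Cl2, rt
Reagents that add atoms: tert-butyl hydroperoxide, CC(C)(C)OO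
Why: Radical allylic C–H oxidation (dirhodium caprolactamate/t-BuOOH): the peroxyl radical abstracts the secondary allylic C6–H, the same regiochemistry as the Δ5-steroid to 7-ketone oxidation, while the tertiary C9–H next to quaternary C10 is shielded, and the mixed peroxide collapses to the conjugated enone.

Step 3
Reactants: 3 methyl 6-oxo-13,14,15,16-tetranorlabd-7-en-12-oate
Product: 4 methyl 6β-hydroxy-13,14,15,16-tetranorlabd-7-en-12-oate
Conditions: NaBH4, CeCl3·7H2O, MeOH, −20 °C
Reagents that add atoms: none
Why: Luche 1,2-reduction in which hydride attacks C6 from the open α face, anti to the syn-axial C10 and C4β methyl groups, so the new stereocentre is the axial 6β-alcohol (6R).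

Step 4
Reactants: 4 methyl 6β-hydroxy-13,14,15,16-tetranorlabd-7-en-12-oate
Product: 6 6β,7β-dihydroxy-13,14,15,16-tetranorlabdano-12,8α-lactone, via epoxy ester 5 (not isolated)
Conditions: VO(acac)2 (5 mol %), t-BuOOH (1.5 equiv), CH2Cl2, 0 °C → rt; then CSA (10 mol %), H2O (2 equiv), rt
Reagents that add atoms: tert-butyl hydroperoxide, CC(C)(C)OO; water, O
Why: Hydroxyl-directed vanadium-catalysed epoxidation (Sharpless–Michaelson type) delivers oxygen syn to the pseudo-axial 6β-OH to give the 7β,8β-epoxide, and acid-catalysed 5-exo opening by the ester carbonyl at tertiary C8 with inversion (epoxy-ester lactonisation) sets 8α-O/8β-Me while C7 keeps its β-oxygen.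

Step 5
Reactants: 6 6β,7β-dihydroxy-13,14,15,16-tetranorlabdano-12,8α-lactone
Product: 7 8α,12-epoxy-13,14,15,16-tetranorlabdane-6β,7β,12-triol (lactol, both C12 anomers)
Conditions: i-Bu2AlH (4 equiv), CH2Cl2, −78 °C; aq. potassium sodium tartrate
Reagents that add atoms: none
Why: Partial reduction of the γ-lactone to the lactol (the tetrahedral aluminium hemiacetal does not collapse at −78 °C, two equivalents being consumed by the diol) touches no ring stereocentre and leaves C12 as an anomeric mixture.

Step 6
Reactants: 8 but-3-en-2-ol (racemic); 9 1-phenyl-1H-tetrazole-5-thiol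
Product: 10 5-(but-3-en-2-ylsulfanyl)-1-phenyl-1H-tetrazole (racemic)
Conditions: PPh3, DIAD, THF, 0 °C → rt
Reagents that add atoms: none
Why: Mitsunobu thioetherification in which the acidic tetrazolethiol displaces the activated secondary allylic alcohol by SN2 (racemic reagent; this centre is destroyed in step 8).

Step 7
Reactants: 10 5-(but-3-en-2-ylsulfanyl)-1-phenyl-1H-tetrazole
Product: 11 5-(but-3-en-2-ylsulfonyl)-1-phenyl-1H-tetrazole (racemic)
Conditions: H2O2 (30% aq.), (NH4)6Mo7O24·4H2O (10 mol %), EtOH, 0 °C → rt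
Reagents that add atoms: hydrogen peroxide, OO
Why: Molybdate-catalysed peroxide oxidation of sulfide to sulfone, which does not epoxidise the unactivated terminal alkene.

Step 8
Reactants: 7 8α,12-epoxy-13,14,15,16-tetranorlabdane-6β,7β,12-triol; 11 5-(but-3-en-2-ylsulfonyl)-1-phenyl-1H-tetrazole
Product: 12 (12E)-labda-12,14-diene-6β,7β,8α-triol
Conditions: 11 (2.5 equiv), KN(SiMe3)2 (5.5 equiv in all), 18-crown-6, THF, −78 °C → rt; AgNO3–SiO2 chromatography
Reagents that add atoms: none
Why: Julia–Kocienski olefination in which the α-sulfonyl carbanion of 11 serves as a reversed-polarity C13 and adds to the electrophilic C12 aldehyde released from the lactol alkoxide, after which Smiles rearrangement and loss of SO2 and tetrazolate form C12=C13 directly on the unprotected triol without a C12 leaving group that the 8α-OH could displace; the E isomer (C11 trans to vinyl) is expected to predominate under non-chelating potassium/crown conditions, but the ratio is uncertain and the Z isomer is removed by chromatography.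

Step 9
Reactants: 12 (12E)-labda-12,14-diene-6β,7β,8α-triol
Product: 13 (12E)-7β-acetoxylabda-12,14-diene-6β,8α-diol (target)
Conditions: Ac2O (1.2 equiv), pyridine, 0 °C; neutral work-up
Reagents that add atoms: acetic anhydride, CC(=O)OC(C)=O
Why: Kinetically selective O-acetylation of the equatorial secondary 7β-OH, since the axial 6β-OH is screened by three syn-axial methyl groups (C4β, C8β, C10) and the 8α-OH is tertiary, the same selectivity as in the acetylation of 7-deacetylforskolin.

## Compound list

1 | (+)-sclareolide (13,14,15,16-tetranorlabdano-12,8α-lactone) | O=C1C[C@H]2[C@](C)(O1)CC[C@H]3C(C)(C)CCC[C@]23C | starting material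
2 | methyl 13,14,15,16-tetranorlabd-7-en-12-oate | COC(=O)C[C@H]1C(C)=CC[C@H]2C(C)(C)CCC[C@@]21C | intermediate
3 | methyl 6-oxo-13,14,15,16-tetranorlabd-7-en-12-oate | COC(=O)C[C@H]1C(C)=CC(=O)[C@H]2C(C)(C)CCC[C@@]21C | intermediate
4 | methyl 6β-hydroxy-13,14,15,16-tetranorlabd-7-en-12-oate | COC(=O)C[C@H]1C(C)=C[C@@H](O)[C@H]2C(C)(C)CCC[C@@]21C | intermediate
5 | methyl 7β,8β-epoxy-6β-hydroxy-13,14,15,16-tetranorlabdan-12-oate | COC(=O)C[C@H]1[C@@]3(C)O[C@H]3[C@@H](O)[C@H]2C(C)(C)CCC[C@@]21C | intermediate (not isolated)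
6 | 6β,7β-dihydroxy-13,14,15,16-tetranorlabdano-12,8α-lactone | O=C1C[C@H]2[C@](C)(O1)[C@@H](O)[C@@H](O)[C@H]3C(C)(C)CCC[C@]23C | intermediate
7 | 8α,12-epoxy-13,14,15,16-tetranorlabdane-6β,7β,12-triol (lactol, C12 anomers) | OC1C[C@H]2[C@](C)(O1)[C@@H](O)[C@@H](O)[C@H]3C(C)(C)CCC[C@]23C | intermediate
8 | but-3-en-2-ol (racemic) | CC(O)C=C | starting material
9 | 1-phenyl-1H-tetrazole-5-thiol | Sc1nnnn1-c1ccccc1 | starting material
10 | 5-(but-3-en-2-ylsulfanyl)-1-phenyl-1H-tetrazole (racemic) | C=CC(C)Sc1nnnn1-c1ccccc1 | intermediate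
11 | 5-(but-3-en-2-ylsulfonyl)-1-phenyl-1H-tetrazole (racemic) | C=CC(C)S(=O)(=O)c1nnnn1-c1ccccc1 | intermediate
12 | (12E)-labda-12,14-diene-6β,7β,8α-triol | C=C/C(C)=C/C[C@H]1[C@](C)(O)[C@@H](O)[C@@H](O)[C@H]2C(C)(C)CCC[C@@]21C | intermediate
13 | (12E)-7β-acetoxylabda-12,14-diene-6β,8α-diol | C=C/C(C)=C/C[C@H]1[C@](C)(O)[C@@H](OC(C)=O)[C@@H](O)[C@H]2C(C)(C)CCC[C@@]21C | target

## Step count and risks

Total steps: 9. Longest linear sequence: 7 (steps 1, 2, 3, 4, 5, 8, 9).

The three steps most likely to fail are steps 1, 4 and 8.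

Step 1 (regiochemistry of the dehydration; Δ8(17) and Δ8(9) isomers may be substantial or even predominate). The fallback sets out from 1 and comes back at 2. Lactone 1 is saponified (KOH, MeOH/H2O) and the carboxylate methylated (MeI, DMF) to the open hydroxy ester methyl 8α-hydroxy-13,14,15,16-tetranorlabdan-12-oate F1. Kinetic E2-type dehydration through the chlorosulfite (SOCl2, pyridine, CH2Cl2, −78 °C) follows; for the equatorial 8α leaving group only the methyl hydrogens are antiperiplanar, so this should give the exocyclic alkene methyl 13,14,15,16-tetranorlabd-8(17)-en-12-oate F2 free of the tetrasubstituted isomer. F2 is then walked one position into the ring (cat. I2 or p-TsOH, benzene, rt, stopped at the trisubstituted stage) to give 2.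

Step 4 (β-face epoxidation against the C10 methyl; epoxide rearrangement instead of lactonisation). The fallback sets out from 3 and comes back at 6.
- Enone 3 is dihydroxylated from the open α face (OsO4 cat., NMO, acetone/H2O) to methyl 7α,8α-dihydroxy-6-oxo-13,14,15,16-tetranorlabdan-12-oate F3, which already carries the correct 8α-OH/8β-Me.
- Acid (p-TsOH cat., toluene) closes the lactone to 7α-hydroxy-6-oxo-13,14,15,16-tetranorlabdano-12,8α-lactone F4.
- Brief equilibration through the enediol (Et3N, MeOH, rt, kept short to avoid β-elimination of the lactone oxygen) moves the axial ketol hydroxyl to the equatorial position, giving 7β-hydroxy-6-oxo-13,14,15,16-tetranorlabdano-12,8α-lactone F5.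
- NaBH4 (MeOH, −20 °C) attacks the ketone from the α face and gives 6.

Step 8 (E/Z ratio of the trisubstituted diene; attack of the alkoxides on the tetrazolyl sulfone). The fallback sets out from 7 and comes back at 12. Lactol 7 is condensed with the stabilised ylide Ph3P=C(CH3)CHO (toluene, 90 °C), which gives the thermodynamically controlled enal (12E)-6β,7β,8α-trihydroxy-15-norlabd-12-en-14-al F6. Methylenation with Ph3P=CH2 (from Ph3PCH3Br and KOt-Bu, THF, 0 °C, excess to cover the three hydroxyls) then gives 12 with the E geometry already fixed.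

## Further compounds

F1 | step 1 | methyl 8α-hydroxy-13,14,15,16-tetranorlabdan-12-oate | COC(=O)C[C@H]1[C@](C)(O)CC[C@H]2C(C)(C)CCC[C@@]21C
F2 | step 1 | methyl 13,14,15,16-tetranorlabd-8(17)-en-12-oate | COC(=O)C[C@H]1C(=C)CC[C@H]2C(C)(C)CCC[C@@]21C
F3 | step 4 | methyl 7α,8α-dihydroxy-6-oxo-13,14,15,16-tetranorlabdan-12-oate | COC(=O)C[C@H]1[C@](C)(O)[C@H](O)C(=O)[C@H]2C(C)(C)CCC[C@@]21C
F4 | step 4 | 7α-hydroxy-6-oxo-13,14,15,16-tetranorlabdano-12,8α-lactone | O=C1C[C@H]2[C@](C)(O1)[C@H](O)C(=O)[C@H]3C(C)(C)CCC[C@]23C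
F5 | step 4 | 7β-hydroxy-6-oxo-13,14,15,16-tetranorlabdano-12,8α-lactone | O=C1C[C@H]2[C@](C)(O1)[C@@H](O)C(=O)[C@H]3C(C)(C)CCC[C@]23C
F6 | step 8 | (12E)-6β,7β,8α-trihydroxy-15-norlabd-12-en-14-al | O=C/C(C)=C/C[C@H]1[C@](C)(O)[C@@H](O)[C@@H](O)[C@H]2C(C)(C)CCC[C@@]21C
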